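**Plan**

- Retrosynthesis: in unit A (the tetralol whose OH is ortho to the biaryl bond) the bond between the two ring-fusion carbons and the bond between C–OH and the aryl-bearing carbon are cut together. This opens its phenol ring and its saturated ring to a 5-aryl-4-methylfuran tied through the CH(iPr)–CH2–CH2–CH(Me) chain to a terminal alkyne. Next the aryl–furyl bond is cut (bromofuran + arylzinc of unit B), and unit B is traced to the same furan-yne without the aryl group.
- Enabling feature: in the phenol ring of unit A the OH-bearing carbon lies between a ring-fusion carbon and the aryl-bearing carbon. This is the retron of the gold-catalysed furan-yne phenol synthesis: phenol O = furan O; C–OH and the fusion carbon next to it = the alkyne; the aryl-, methyl- and H-bearing carbons and the second fusion carbon = furan C5, C4, C3, C2.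
- Forward: (+)-menthol → (+)-menthone → cleavage of the C1–C6 bond (ozonolysis of the kinetic silyl enol ether) → aldehyde to alkyne, acid to 4-methylfuran → furan-yne 10. One portion of 10 is cyclised with gold to the unit B tetralol 11, silylated and brominated para to oxygen (13). A second portion is C-silylated and brominated at furan C5 (15). Negishi coupling and desilylation follow, and a last gold cascade closes the phenol ring and, as the final ring of the skeleton, the saturated ring of unit A.
- Stereochemistry: all four stereocentres are C2 and C5 of (+)-menthone, used twice. They become the CH(iPr) and CH(Me) centres of each unit (trans, 1S,4R in cadalane numbering), and no step makes or breaks a bond at them.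

Key step: step 14

Remark: the SMILES leaves the configuration of the hindered biaryl axis open; the route does not control it, and the target is taken as defined by its four carbon stereocentres.

**Step 1**
Reactants: 1 (1S,2R,5S)-(+)-menthol
Product: 2 (2R,5S)-(+)-menthone
Conditions: TEMPO (cat.), NaOCl, KBr (cat.), NaHCO3, CH2Cl2/H2O, 0 °C
Reagents that add atoms: none
Why: Anelli oxidation of the secondary alcohol under buffered two-phase conditions should give the ketone without epimerising the adjacent CH(iPr) centre.

**Step 2**
Reactants: 2 (2R,5S)-(+)-menthone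
Product: 3 trimethylsilyl enol ether of 2 with the double bond between C1 and C6
Conditions: LDA, THF, −78 °C; TMSCl, −78 °C → rt
Reagents that add atoms: chlorotrimethylsilane C[Si](C)(C)Cl
Why: Kinetic deprotonation by LDA should occur at the CH2 group and not at the hindered CH(iPr), and O-silylation traps this less substituted enolate, so the C1–C6 bond is marked for cleavage while both stereocentres stay untouched.

**Step 3**
Reactants: 3 trimethylsilyl enol ether
Product: 4 (2R,5S)-5-methyl-6-oxo-2-(propan-2-yl)hexanoic acid (used crude)
Conditions: O3, CH2Cl2/MeOH, −78 °C; Me2S, −78 °C → rt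
Reagents that add atoms: ozone [O-][O+]=O
Why: Ozonolysis of a silyl enol ether cleaves the enol double bond to a carboxylic acid at the oxygen-bearing carbon and, after reductive work-up, an aldehyde at the other carbon, with neither stereocentre taking part.

**Step 4**
Reactants: 4 aldehyde acid
Product: 5 (2R,5S)-5-methyl-2-(propan-2-yl)hept-6-ynoic acid
Conditions: dimethyl (1-diazo-2-oxopropyl)phosphonate, K2CO3, MeOH, 0 °C → rt; then acidify
Reagents that add atoms: dimethyl (1-diazo-2-oxopropyl)phosphonate CC(=O)C(=[N+]=[N-])P(=O)(OC)OC
Why: Ohira–Bestmann (Seyferth–Gilbert) homologation should convert the aldehyde into the terminal alkyne while the carboxylate is inert, and adding the aldehyde to the preformed reagent anion at 0 °C limits epimerisation of the α-methyl centre.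

**Step 5**
Reactants: 5 alkyne acid
Product: 6 (2R,5S)-N-methoxy-N,5-dimethyl-2-(propan-2-yl)hept-6-ynamide
Conditions: CDI, CH2Cl2, rt; MeNH(OMe)·HCl, rt
Reagents that add atoms: N,O-dimethylhydroxylamine hydrochloride CNOC.Cl
Why: Activation as the acyl imidazole and aminolysis should give the Weinreb amide under weakly basic conditions that do not enolise the α-branched acyl group.

**Step 6**
Reactants: 6 Weinreb amide; 7 2-methylprop-2-en-1-ol
Product: 10 2-[(3R,6S)-2,6-dimethyloct-7-yn-3-yl]-4-methylfuran, via dilithiated methallyl alcohol 8 (not isolated), via hydroxy ketone 9 (not isolated)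
Conditions: 7 (excess), n-BuLi, TMEDA, Et2O, 0 °C → rt; add 6, THF, −78 → −20 °C; H2O; then TsOH·H2O (cat.), CH2Cl2, rt
Reagents that add atoms: none
Why: After one equivalent of the dianion has deprotonated the alkyne, its allylic carbon should add once to the Weinreb amide (organolithium ketone synthesis), and the γ-hydroxy ketone then closes to the hemiketal and dehydrates under acid, the exocyclic methylene moving into the ring to give the aromatic 4-methylfuran (Paal–Knorr-type cyclodehydration).

**Step 7**
Reactants: 10 furan-yne
Product: 11 (5R,8S)-3,8-dimethyl-5-(propan-2-yl)-5,6,7,8-tetrahydronaphthalen-1-ol (unit B tetralol)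
Conditions: (Mes3P)AuNTf2 (cat.), CH2Cl2, rt
Reagents that add atoms: none
Why: The gold-catalysed furan-yne phenol synthesis (Hashmi phenol synthesis) should close the saturated ring by 6-exo attack of furan C2 on the activated alkyne and rebuild the furan as a phenol whose OH sits on the former alkyne terminus, next to the ring fusion, with both chain stereocentres carried over unchanged.

**Step 8**
Reactants: 11 unit B tetralol
Product: 12 tert-butyldimethylsilyl ether of 11
Conditions: TBSCl, imidazole, DMF, 40 °C
Reagents that add atoms: tert-butyldimethylsilyl chloride CC(C)(C)[Si](C)(C)Cl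
Why: Standard silylation should mask the phenol for the organolithium step and place a bulky group beside the free ortho position.

**Step 9**
Reactants: 12 silyl ether
Product: 13 4-bromo derivative of 12 (bromine para to the silyloxy group)
Conditions: NBS, MeCN, 0 °C → rt, dark
Reagents that add atoms: N-bromosuccinimide O=C1CCC(=O)N1Br
Why: Electrophilic aromatic bromination of a 2,3,5-trialkylphenol ether should go para to oxygen, as is usual for this substitution pattern, and the silyl group shields the only other activated position.

**Step 10**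
Reactants: 10 furan-yne
Product: 14 [(3S,6R)-3,7-dimethyl-6-(4-methylfuran-2-yl)oct-1-yn-1-yl]trimethylsilane
Conditions: n-BuLi (1.05 equiv), THF, −78 °C; TMSCl, −78 → 0 °C
Reagents that add atoms: chlorotrimethylsilane C[Si](C)(C)Cl
Why: One equivalent of base at −78 °C should remove only the acetylenic proton, which is far more acidic than the furan or propargylic C–H, and C-silylation masks the alkyne for the coupling.

**Step 11**
Reactants: 14 C-silylated furan-yne
Product: 15 5-bromofuran derived from 14 (used at once)
Conditions: NBS (1.0 equiv), DMF, −20 °C, dark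
Reagents that add atoms: N-bromosuccinimide O=C1CCC(=O)N1Br
Why: Electrophilic bromination of a furan should take place at its only free α-position, which is much more reactive than the β C–H, and the silyl alkyne is inert to NBS without a silver salt.

**Step 12**
Reactants: 13 aryl bromide; 15 bromofuran
Product: 18 bis-silylated aryl furan, via aryllithium 16 (not isolated), via arylzinc chloride 17 (not isolated)
Conditions: 13, t-BuLi (2.0 equiv), THF, −78 °C; ZnCl2, −78 °C → rt; 15, Pd2(dba)3 (cat.), SPhos, THF, 50 °C
Reagents that add atoms: none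
Why: Bromine–lithium exchange, transmetalation to zinc and Negishi coupling with a zerovalent palladium/SPhos catalyst should join the di-ortho-substituted arylzinc to the bromofuran, the five-membered partner keeping the new bond only tri-ortho-substituted and the silyl groups being inert to the neutral organozinc.

**Step 13**
Reactants: 18 bis-silylated aryl furan
Product: 19 (5R,8S)-4-{5-[(3R,6S)-2,6-dimethyloct-7-yn-3-yl]-3-methylfuran-2-yl}-3,8-dimethyl-5-(propan-2-yl)-5,6,7,8-tetrahydronaphthalen-1-ol
Conditions: TBAF, THF, 0 °C → rt
Reagents that add atoms: none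
Why: Fluoride should cleave both the alkynyl C–Si bond and the aryl silyl ether in one operation, freeing the terminal alkyne and the phenol of unit B.

**Step 14**
Reactants: 19 aryl furan-yne
Product: 20 target, the 7,5'-linked dimer of (1S,4R)-8-hydroxycalamenene (CNP0145304.1)
Conditions: (Mes3P)AuNTf2 (5 mol %), CH2Cl2, rt (40 °C if slow), argon
Reagents that add atoms: none
Why: Cationic monovalent gold activates the terminal alkyne, furan C2 attacks the internal alkyne carbon (this bond joins the two future ring-fusion carbons and closes the saturated ring), the cyclopropyl gold carbenoid opens the furan to a (Z)-dienyl aryl ketone carrying a vinyl gold carbene, the ketone oxygen adds to the carbene carbon to give an oxepine/arene oxide, and epoxide opening with proton loss gives the phenol. The closest known reaction type is the gold-catalysed furan-yne phenol synthesis (Hashmi phenol synthesis), which is known for carbon tethers and for 5-aryl furans that give hydroxybiaryls. The saturated ring closes in the 6-exo-dig mode, and the phenol ring closes between the ketone carbon (former furan C5) and the alkyne terminus through the oxepine–arene oxide valence isomerisation before it aromatises. No stereocentre is formed or touched: the CH(Me) and CH(iPr) centres from menthone lie outside the reacting π system, so the trans (1S,4R) relation is fixed by the chain, while the biaryl axis arises here without control. The step needs the oxygen placed ortho to both the ring fusion and the aryl group, which is secured because oxygen is transferred only to the alkyne terminus and the arene oxide opens at the aryl-substituted carbon, from where proton loss gives the phenol directly; the free phenol of unit B should not interfere, since the reaction tolerates its own phenolic product.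

**Compound list**

1 | (1S,2R,5S)-(+)-menthol, (1S,2R,5S)-5-methyl-2-(propan-2-yl)cyclohexan-1-ol | C[C@H]1CC[C@@H]([C@@H](O)C1)C(C)C | starting material
2 | (2R,5S)-(+)-menthone, (2R,5S)-5-methyl-2-(propan-2-yl)cyclohexan-1-one | C[C@H]1CC[C@@H](C(=O)C1)C(C)C | intermediate
3 | trimethyl{[(3S,6R)-3-methyl-6-(propan-2-yl)cyclohex-1-en-1-yl]oxy}silane | C[C@H]1CC[C@@H](C(O[Si](C)(C)C)=C1)C(C)C | intermediate
4 | (2R,5S)-5-methyl-6-oxo-2-(propan-2-yl)hexanoic acid | C[C@H](C=O)CC[C@@H](C(=O)O)C(C)C | intermediate
5 | (2R,5S)-5-methyl-2-(propan-2-yl)hept-6-ynoic acid | C[C@H](C#C)CC[C@@H](C(=O)O)C(C)C | intermediate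
6 | (2R,5S)-N-methoxy-N,5-dimethyl-2-(propan-2-yl)hept-6-ynamide | C[C@H](C#C)CC[C@@H](C(=O)N(C)OC)C(C)C | intermediate
7 | 2-methylprop-2-en-1-ol (methallyl alcohol) | CC(=C)CO | starting material
8 | lithium 2-(lithiomethyl)prop-2-en-1-olate (dilithiated 7) | [Li]CC(=C)CO[Li] | intermediate
9 | (5R,8S)-1-hydroxy-8-methyl-2-methylidene-5-(propan-2-yl)dec-9-yn-4-one | C[C@H](C#C)CC[C@@H](C(=O)CC(=C)CO)C(C)C | intermediate
10 | 2-[(3R,6S)-2,6-dimethyloct-7-yn-3-yl]-4-methylfuran | C[C@H](C#C)CC[C@@H](c1cc(C)co1)C(C)C | intermediate
11 | (5R,8S)-3,8-dimethyl-5-(propan-2-yl)-5,6,7,8-tetrahydronaphthalen-1-ol, (1S,4R)-8-hydroxycalamenene | C[C@H]1CC[C@H](C(C)C)c2cc(C)cc(O)c12 | intermediate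
12 | tert-butyl{[(5R,8S)-3,8-dimethyl-5-(propan-2-yl)-5,6,7,8-tetrahydronaphthalen-1-yl]oxy}dimethylsilane | C[C@H]1CC[C@H](C(C)C)c2cc(C)cc(O[Si](C)(C)C(C)(C)C)c12 | intermediate
13 | {[(5R,8S)-4-bromo-3,8-dimethyl-5-(propan-2-yl)-5,6,7,8-tetrahydronaphthalen-1-yl]oxy}(tert-butyl)dimethylsilane | C[C@H]1CC[C@H](C(C)C)c2c(Br)c(C)cc(O[Si](C)(C)C(C)(C)C)c12 | intermediate
14 | [(3S,6R)-3,7-dimethyl-6-(4-methylfuran-2-yl)oct-1-yn-1-yl]trimethylsilane | C[C@H](C#C[Si](C)(C)C)CC[C@@H](c1cc(C)co1)C(C)C | intermediate
15 | [(3S,6R)-6-(5-bromo-4-methylfuran-2-yl)-3,7-dimethyloct-1-yn-1-yl]trimethylsilane | C[C@H](C#C[Si](C)(C)C)CC[C@@H](c1cc(C)c(Br)o1)C(C)C | intermediate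
16 | aryllithium from 13 (Li in place of Br) | C[C@H]1CC[C@H](C(C)C)c2c([Li])c(C)cc(O[Si](C)(C)C(C)(C)C)c12 | intermediate
17 | arylzinc chloride from 13 (ZnCl in place of Br) | C[C@H]1CC[C@H](C(C)C)c2c([Zn]Cl)c(C)cc(O[Si](C)(C)C(C)(C)C)c12 | intermediate
18 | tert-butyl{[(5R,8S)-4-{5-[(3R,6S)-2,6-dimethyl-8-(trimethylsilyl)oct-7-yn-3-yl]-3-methylfuran-2-yl}-3,8-dimethyl-5-(propan-2-yl)-5,6,7,8-tetrahydronaphthalen-1-yl]oxy}dimethylsilane | C[C@H](C#C[Si](C)(C)C)CC[C@@H](c1cc(C)c(-c2c(C)cc(O[Si](C)(C)C(C)(C)C)c3c2[C@@H](C(C)C)CC[C@@H]3C)o1)C(C)C | intermediate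
19 | (5R,8S)-4-{5-[(3R,6S)-2,6-dimethyloct-7-yn-3-yl]-3-methylfuran-2-yl}-3,8-dimethyl-5-(propan-2-yl)-5,6,7,8-tetrahydronaphthalen-1-ol | C[C@H](C#C)CC[C@@H](c1cc(C)c(-c2c(C)cc(O)c3c2[C@@H](C(C)C)CC[C@@H]3C)o1)C(C)C | intermediate
20 | (5R,8S)-2-[(5S,8R)-4-hydroxy-2,5-dimethyl-8-(propan-2-yl)-5,6,7,8-tetrahydronaphthalen-1-yl]-3,8-dimethyl-5-(propan-2-yl)-5,6,7,8-tetrahydronaphthalen-1-ol | Cc1cc2c(c(O)c1-c1c(C)cc(O)c3c1[C@@H](C(C)C)CC[C@@H]3C)[C@@H](C)CC[C@@H]2C(C)C | target

**Totals**

Total step count: 14. Longest linear sequence: 12 steps (steps 1–9, then 12–14).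

**Steps most likely to fail**

Step 14. The cascade may be slow or misdirected: the six-membered ring has to form through an unconstrained four-carbon tether next to a very hindered aryl ketone intermediate, so alkyne hydration or oligomerisation may compete, and the arene oxide may open with aryl migration to a regioisomeric phenol. The fallback joins the two tetralols after both ring systems exist; it sets out from 11 (with 13 as the partner) and comes back at 20. Amine-directed ortho-bromination of 11 (NBS, catalytic i-Pr2NH, CH2Cl2) should give (5R,8S)-2-bromo-3,8-dimethyl-5-(propan-2-yl)-5,6,7,8-tetrahydronaphthalen-1-ol F1. Negishi coupling of F1 with two equivalents of arylzinc 17 (made from 13 as in step 12; the first equivalent is consumed by the phenol and returns 12 on work-up) with Pd2(dba)3/RuPhos in THF/NMP at 70 °C should give the mono-silyl ether of the target F2. TBAF then gives 20.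

Step 12. The electron-rich 2-bromofuran may decompose before or during the coupling, and slow transmetalation of the di-ortho-substituted arylzinc may lead to protodemetalation or homocoupling. The fallback builds the furan onto the aryl group instead of coupling; it sets out from 13 and 6 and comes back at 19. Bromine–lithium exchange on 13 and addition of the aryllithium 16 to methacrolein should give the 1-aryl-2-methylprop-2-en-1-ol F3 (both carbinol epimers serve, since this carbon becomes furan C5). Double deprotonation of F3 (n-BuLi, TMEDA, as for 7) and addition to Weinreb amide 6 should give the hydroxy ketone F4, which TsOH cyclodehydrates as in step 6 to the silyl-protected aryl furan-yne F5. TBAF then gives 19.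

Step 6. The strongly basic dianion may enolise the α-branched Weinreb amide (epimerisation at the CH(iPr) centre or return of starting amide), and incomplete metalation of 7 may leave n-BuLi that adds in its place. The fallback uses an ynone instead; it sets out from 6 and comes back at 10. Addition of the lithium acetylide of tert-butyldimethyl(prop-2-yn-1-yloxy)silane (excess, THF, −78 °C) to 6 should give the ynone (5R,8S)-1-[(tert-butyldimethylsilyl)oxy]-8-methyl-5-(propan-2-yl)deca-2,9-diyn-4-one F6. Conjugate addition of Me2CuLi should give the β-methyl enone (5R,8S)-1-[(tert-butyldimethylsilyl)oxy]-2,8-dimethyl-5-(propan-2-yl)dec-2-en-9-yn-4-one F7 as an E/Z mixture. HCl in THF/MeOH then removes the silyl group, equilibrates the double bond and cyclodehydrates the γ-hydroxy enone to 10.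

**Further compounds**

F1 | step 14 | (5R,8S)-2-bromo-3,8-dimethyl-5-(propan-2-yl)-5,6,7,8-tetrahydronaphthalen-1-ol | C[C@H]1CC[C@H](C(C)C)c2cc(C)c(Br)c(O)c12
F2 | step 14 | mono-tert-butyldimethylsilyl ether of 20 (silyl on the unit B oxygen) | Cc1cc2c(c(O)c1-c1c(C)cc(O[Si](C)(C)C(C)(C)C)c3c1[C@@H](C(C)C)CC[C@@H]3C)[C@@H](C)CC[C@@H]2C(C)C
F3 | step 12 | 1-[(5S,8R)-4-{[tert-butyl(dimethyl)silyl]oxy}-2,5-dimethyl-8-(propan-2-yl)-5,6,7,8-tetrahydronaphthalen-1-yl]-2-methylprop-2-en-1-ol (carbinol epimers) | C=C(C)C(O)c1c(C)cc(O[Si](C)(C)C(C)(C)C)c2c1[C@@H](C(C)C)CC[C@@H]2C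
F4 | step 12 | hydroxy ketone from F3 and 6 (aryl-substituted analogue of 9) | C[C@H](C#C)CC[C@@H](C(=O)CC(=C)C(O)c1c(C)cc(O[Si](C)(C)C(C)(C)C)c2c1[C@@H](C(C)C)CC[C@@H]2C)C(C)C
F5 | step 12 | tert-butyldimethylsilyl ether of 19 | C[C@H](C#C)CC[C@@H](c1cc(C)c(-c2c(C)cc(O[Si](C)(C)C(C)(C)C)c3c2[C@@H](C(C)C)CC[C@@H]3C)o1)C(C)C
F6 | step 6 | (5R,8S)-1-[(tert-butyldimethylsilyl)oxy]-8-methyl-5-(propan-2-yl)deca-2,9-diyn-4-one | C[C@H](C#C)CC[C@@H](C(=O)C#CCO[Si](C)(C)C(C)(C)C)C(C)C
F7 | step 6 | (5R,8S)-1-[(tert-butyldimethylsilyl)oxy]-2,8-dimethyl-5-(propan-2-yl)dec-2-en-9-yn-4-one (E/Z mixture) | C[C@H](C#C)CC[C@@H](C(=O)C=C(C)CO[Si](C)(C)C(C)(C)C)C(C)C
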